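**Retrosynthetic overview**

1. The target, the (2S)-6-geranyl flavanone 21, comes from its tetrakis-MOM ether 20 by acid deprotection. Compound 20 comes from the 2'-hydroxychalcone 19 by a catalyst-controlled oxa-Michael closure of ring C (O1–C2). Ring C is the only ring made; rings A and B are carried from phloroglucinol and 5-hydroxyvanillin.
2. The strategy rests on ring A: C4a and C8a are neighbouring carbons that carry the C4 ketone and O1, and the C5 oxygen sits next to C4a. An aryne across C4a–C8a can therefore take up the carboxyl group of the ring B cinnamic acid 16, oxygen at C8a and acyl carbon at C4a, with the C5 alkoxy group deciding the orientation.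
3. In 19 only the C8a oxygen is free (C5–O stays a MOM ether), so closure can give only the 6-geranyl flavanone. Hot fluoride is known to close such chalcones racemically, so the key step ends with an alkaline treatment that reopens any flavanone to the chalcone.
4. Aryne precursor 12: phloroglucinol, bis-MOM ether, TIPS ether, lithiation between the MOM groups and geranylation, desilylation, ortho-bromination, retro-Brook shift and triflation. Acid 16: MOM protection and Knoevenagel–Doebner condensation.

Key step: step 9

Assumption: of the two pseudoenantiomeric cinchona thioureas, the quinidine-derived one is taken to deliver the 2S flavanone; the sense is to be confirmed on a small scale, and the quinine-derived catalyst would replace it if the sense is the opposite.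

**Route**

Step 1
Reactants: 1 phloroglucinol
Product: 2 3,5-bis(methoxymethoxy)phenol
Conditions: MOMCl (2.0 equiv), i-Pr2NEt (2.2 equiv), DMF, 0 °C → rt; chromatography
Reagents that add atoms: chloromethyl methyl ether, COCCl
Why: Williamson-type O-alkylation is statistical among three equivalent hydroxyls, so two equivalents of MOMCl should favour the bis-ether, which is separated on silica from the mono-ether (resubmitted) and the tris-ether.

Step 2
Reactants: 2 3,5-bis(methoxymethoxy)phenol
Product: 3 triisopropyl[3,5-bis(methoxymethoxy)phenoxy]silane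
Conditions: TIPSCl (1.2 equiv), imidazole, DMF, rt
Reagents that add atoms: chlorotriisopropylsilane, CC(C)[Si](Cl)(C(C)C)C(C)C
Why: Standard silylation of a phenol; the bulky TIPS ether withstands n-BuLi and does not direct metalation to its own ortho positions.

Step 3
Reactants: 3 triisopropyl[3,5-bis(methoxymethoxy)phenoxy]silane; 4 geranyl bromide
Product: 6 triisopropyl[4-geranyl-3,5-bis(methoxymethoxy)phenoxy]silane, via aryllithium 5 (not isolated)
Conditions: n-BuLi (1.15 equiv), THF, 0 °C → rt; then 4, −78 °C → rt
Reagents that add atoms: none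
Why: Directed ortho-metalation should occur at the one C–H flanked by two chelating OMOM groups, and the aryllithium displaces the primary allylic bromide by SN2 substitution with the E olefin unchanged.

Step 4
Reactants: 6 triisopropyl[4-geranyl-3,5-bis(methoxymethoxy)phenoxy]silane
Product: 7 4-geranyl-3,5-bis(methoxymethoxy)phenol
Conditions: TBAF (1.1 equiv), THF, 0 °C; aq. NH4Cl
Reagents that add atoms: none
Why: Fluoride-mediated cleavage of the aryl silyl ether leaves the MOM acetals and the olefins untouched.

Step 5
Reactants: 7 4-geranyl-3,5-bis(methoxymethoxy)phenol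
Product: 8 2-bromo-4-geranyl-3,5-bis(methoxymethoxy)phenol
Conditions: NBS (1.0 equiv), i-Pr2NH (10 mol%), CH2Cl2, −78 °C, dark; aq. Na2S2O3
Reagents that add atoms: N-bromosuccinimide, O=C1CCC(=O)N1Br
Why: Amine-catalysed electrophilic ortho-bromination of a phenol; the ring position ortho to OH and para to OMOM should react far faster than the isolated olefins at −78 °C, and the symmetry of 7 makes both ortho positions equivalent.

Step 6
Reactants: 8 2-bromo-4-geranyl-3,5-bis(methoxymethoxy)phenol
Product: 12 4-geranyl-3,5-bis(methoxymethoxy)-2-(trimethylsilyl)phenyl trifluoromethanesulfonate, via TMS ether 9 (not isolated), via aryllithium 10 (not isolated), via lithium silylphenoxide 11 (not isolated)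
Conditions: HMDS, THF, 65 °C, then evaporate; n-BuLi (1.1 equiv), THF, −100 → −78 °C; PhNTf2 (1.2 equiv), −78 °C → rt
Reagents that add atoms: hexamethyldisilazane, C[Si](C)(C)N[Si](C)(C)C; N-phenylbis(trifluoromethanesulfonimide), O=S(=O)(N(c1ccccc1)S(=O)(=O)C(F)(F)F)C(F)(F)F
Why: O-silylation, bromine–lithium exchange and the retro-Brook 1,3 O→C silyl shift give the lithium ortho-silylphenoxide, which PhNTf2 triflates on oxygen; this is the standard route to ortho-silylaryl triflates.

Step 7
Reactants: 13 5-hydroxyvanillin
Product: 14 3-methoxy-4,5-bis(methoxymethoxy)benzaldehyde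
Conditions: MOMCl (2.6 equiv), i-Pr2NEt (3 equiv), CH2Cl2, 0 °C → rt
Reagents that add atoms: chloromethyl methyl ether, COCCl
Why: Williamson-type acetalisation of both catechol hydroxyls gives a protecting group that tolerates fluoride and base and is removed together with the ring A MOM ethers at the end.

Step 8
Reactants: 14 3-methoxy-4,5-bis(methoxymethoxy)benzaldehyde
Product: 16 (E)-3-[3-methoxy-4,5-bis(methoxymethoxy)phenyl]acrylic acid, via arylidenemalonic acid 15 (not isolated)
Conditions: malonic acid (2 equiv), pyridine, piperidine (10 mol%), 85 °C; ice-cold aq. citric acid work-up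
Reagents that add atoms: malonic acid, OC(=O)CC(=O)O
Why: Knoevenagel–Doebner condensation with decarboxylation gives the E acid, and the pyridine-buffered medium and mild acidification should spare the MOM acetals.

Step 9
Reactants: 12 4-geranyl-3,5-bis(methoxymethoxy)-2-(trimethylsilyl)phenyl trifluoromethanesulfonate; 16 (E)-3-[3-methoxy-4,5-bis(methoxymethoxy)phenyl]acrylic acid
Product: 19 (E)-1-[3-geranyl-6-hydroxy-2,4-bis(methoxymethoxy)phenyl]-3-[3-methoxy-4,5-bis(methoxymethoxy)phenyl]prop-2-en-1-one, via aryne 17 (not isolated), via racemic flavanone 18 (not isolated)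
Conditions: 16 (1.5 equiv), CsF (4 equiv), THF, sealed tube, 110 °C; then KOH, MeOH/H2O, rt; AcOH to pH 6, 0 °C
Reagents that add atoms: none
Why: Fluoride attacks silicon and triflate leaves, giving the aryne 17 across C4a–C8a (flavanone numbering), and the cesium carboxylate of 16 adds through oxygen to C8a, the aryne carbon remote from the C5 OMOM group, because the aryl anion then develops at C4a beside the inductively stabilising C–O bond, as is usual for 3-alkoxyarynes. The anion attacks the adjacent ester carbonyl through a four-membered alkoxide that opens to the ortho-acyl phenoxide (an anionic Fries-type 1,3 O→C acyl shift), so O1–C8a and C4–C4a form in one operation; the closest known reaction type is the CsF-mediated insertion of arynes into the C–O bond of carboxylic acids to give ortho-hydroxyaryl ketones. No ring and no stereocenter is carried out of this step: hot fluoride is expected to close part of the chalcone phenoxide to the racemic flavanone 18 by 6-endo-trig oxa-Michael addition, and the KOH treatment in the same flask should reopen it by E1cB elimination to the chalcone phenoxide, the thermodynamic sink in strong base, which cold AcOH protonates. The selectivity needed is regiochemical (oxygen at C8a, acyl at C4a) and is secured by the C5 alkoxy group flanking the aryne, while the aprotic hot medium favours acyl transfer over protonation of the aryl anion and the excess of acid suppresses O-arylation of the product phenoxide by a second aryne.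

Step 10
Reactants: 19 (E)-1-[3-geranyl-6-hydroxy-2,4-bis(methoxymethoxy)phenyl]-3-[3-methoxy-4,5-bis(methoxymethoxy)phenyl]prop-2-en-1-one
Product: 20 (2S)-6-geranyl-5,7-bis(methoxymethoxy)-2-[3-methoxy-4,5-bis(methoxymethoxy)phenyl]chroman-4-one
Conditions: N-[3,5-bis(trifluoromethyl)phenyl]-N'-[(9R)-6'-methoxycinchonan-9-yl]thiourea (quinidine-derived, 10 mol%), toluene, 0 °C → rt; monitored by chiral HPLC
Reagents that add atoms: none
Why: In this organocatalytic intramolecular oxa-Michael addition the quinuclidine nitrogen deprotonates the C8a hydroxyl while the thiourea hydrogen-bonds to the enone carbonyl, so the phenoxide adds to C2 in a 6-endo-trig closure within a chiral ion pair and the catalyst sets the 2S centre; the reaction is stopped before reversible ring opening erodes the enantiomeric purity.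

Step 11
Reactants: 20 (2S)-6-geranyl-5,7-bis(methoxymethoxy)-2-[3-methoxy-4,5-bis(methoxymethoxy)phenyl]chroman-4-one
Product: 21 (2S)-6-geranyl-5,7-dihydroxy-2-(3,4-dihydroxy-5-methoxyphenyl)chroman-4-one (CNP0110161.1)
Conditions: 3 M HCl (aq.), MeOH, 45 °C, argon; cold aq. NaHCO3 to pH 5–6
Reagents that add atoms: none
Why: Acid-catalysed methanolysis of the four aryl MOM acetals should proceed under conditions too mild to protonate the geranyl olefins, and since ring opening of flavanones is base-promoted the 2S centre should persist.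

**Compound list**

1 | phloroglucinol | Oc1cc(O)cc(O)c1 | starting material
2 | 3,5-bis(methoxymethoxy)phenol | Oc1cc(OCOC)cc(OCOC)c1 | intermediate
3 | triisopropyl[3,5-bis(methoxymethoxy)phenoxy]silane | CC(C)[Si](Oc1cc(OCOC)cc(OCOC)c1)(C(C)C)C(C)C | intermediate
4 | geranyl bromide, (2E)-1-bromo-3,7-dimethylocta-2,6-diene | CC(C)=CCC/C(C)=C/CBr | starting material
5 | [2,6-bis(methoxymethoxy)-4-(triisopropylsilyloxy)phenyl]lithium | [Li]c1c(OCOC)cc(O[Si](C(C)C)(C(C)C)C(C)C)cc1OCOC | intermediate (not isolated)
6 | triisopropyl[4-geranyl-3,5-bis(methoxymethoxy)phenoxy]silane | CC(C)[Si](Oc1cc(OCOC)c(C/C=C(\C)CCC=C(C)C)c(OCOC)c1)(C(C)C)C(C)C | intermediate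
7 | 4-geranyl-3,5-bis(methoxymethoxy)phenol | Oc1cc(OCOC)c(C/C=C(\C)CCC=C(C)C)c(OCOC)c1 | intermediate
8 | 2-bromo-4-geranyl-3,5-bis(methoxymethoxy)phenol | Oc1cc(OCOC)c(C/C=C(\C)CCC=C(C)C)c(OCOC)c1Br | intermediate
9 | [2-bromo-4-geranyl-3,5-bis(methoxymethoxy)phenoxy]trimethylsilane | C[Si](C)(C)Oc1cc(OCOC)c(C/C=C(\C)CCC=C(C)C)c(OCOC)c1Br | intermediate (not isolated)
10 | [3-geranyl-2,4-bis(methoxymethoxy)-6-(trimethylsilyloxy)phenyl]lithium | C[Si](C)(C)Oc1cc(OCOC)c(C/C=C(\C)CCC=C(C)C)c(OCOC)c1[Li] | intermediate (not isolated)
11 | lithium 4-geranyl-3,5-bis(methoxymethoxy)-2-(trimethylsilyl)phenoxide | [Li]Oc1cc(OCOC)c(C/C=C(\C)CCC=C(C)C)c(OCOC)c1[Si](C)(C)C | intermediate (not isolated)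
12 | 4-geranyl-3,5-bis(methoxymethoxy)-2-(trimethylsilyl)phenyl trifluoromethanesulfonate | C[Si](C)(C)c1c(OS(=O)(=O)C(F)(F)F)cc(OCOC)c(C/C=C(\C)CCC=C(C)C)c1OCOC | intermediate
13 | 5-hydroxyvanillin, 3,4-dihydroxy-5-methoxybenzaldehyde | COc1cc(C=O)cc(O)c1O | starting material
14 | 3-methoxy-4,5-bis(methoxymethoxy)benzaldehyde | COc1cc(C=O)cc(OCOC)c1OCOC | intermediate
15 | 2-[3-methoxy-4,5-bis(methoxymethoxy)benzylidene]malonic acid | COc1cc(C=C(C(=O)O)C(=O)O)cc(OCOC)c1OCOC | intermediate (not isolated)
16 | (E)-3-[3-methoxy-4,5-bis(methoxymethoxy)phenyl]acrylic acid | COc1cc(/C=C/C(=O)O)cc(OCOC)c1OCOC | intermediate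
17 | 4-geranyl-3,5-bis(methoxymethoxy)benzyne (triple bond C1–C2) | COCOC1=CC#CC(OCOC)=C1C/C=C(\C)CCC=C(C)C | intermediate (not isolated)
18 | racemic 6-geranyl-5,7-bis(methoxymethoxy)-2-[3-methoxy-4,5-bis(methoxymethoxy)phenyl]chroman-4-one | COc1cc(C2CC(=O)c3c(cc(OCOC)c(C/C=C(\C)CCC=C(C)C)c3OCOC)O2)cc(OCOC)c1OCOC | intermediate (not isolated; forms in part and is reopened in the same flask)
19 | (E)-1-[3-geranyl-6-hydroxy-2,4-bis(methoxymethoxy)phenyl]-3-[3-methoxy-4,5-bis(methoxymethoxy)phenyl]prop-2-en-1-one | COc1cc(/C=C/C(=O)c2c(O)cc(OCOC)c(C/C=C(\C)CCC=C(C)C)c2OCOC)cc(OCOC)c1OCOC | intermediate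
20 | (2S)-6-geranyl-5,7-bis(methoxymethoxy)-2-[3-methoxy-4,5-bis(methoxymethoxy)phenyl]chroman-4-one | COc1cc([C@@H]2CC(=O)c3c(cc(OCOC)c(C/C=C(\C)CCC=C(C)C)c3OCOC)O2)cc(OCOC)c1OCOC | intermediate
21 | (2S)-6-geranyl-5,7-dihydroxy-2-(3,4-dihydroxy-5-methoxyphenyl)chroman-4-one | COc1cc([C@@H]2CC(=O)c3c(cc(O)c(C/C=C(\C)CCC=C(C)C)c3O)O2)cc(O)c1O | target

**Step count and risks**

Total steps: 11. Longest linear sequence: 9 (steps 1–6, then 9–11); steps 7–8 form the second branch.

Steps most likely to fail:

1. Step 9. The aryl anion may be protonated before the acyl shift, which would give simple O-arylation, the aryne may be consumed in ene reactions with the geranyl olefins, or the alkaline reopening may be incomplete. The fallback sets out from bromophenol 8 and acid 16 and comes back at chalcone 19. Esterification (EDC·HCl, DMAP, CH2Cl2) would give the aryl cinnamate F1. Treatment with t-BuLi (2 equiv, THF/Et2O, −100 °C) should exchange bromine for lithium faster than it adds to the ester. The ortho-lithiated ester is the same species the aryne route passes through; it should undergo the 1,3 O→C acyl shift (anionic Fries rearrangement triggered by halogen–metal exchange) to the lithium phenoxide of 19, which is quenched cold with aq. NH4Cl.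

2. Step 10. Closure of an unactivated chalcone under the bifunctional catalyst may be slow, facial selectivity may be poor, and reversible ring opening may erode the enantiomeric purity. The fallback sets out from chalcone 19 and comes back at flavanone 20. NaOAc in refluxing EtOH would give the racemic flavanone 18, which is resolved by preparative chiral-phase SFC into 20 and the (2R)-flavanone F2. F2 is reopened with KOH in MeOH/H2O to chalcone 19 and recycled, so the resolution loses no material in principle.

3. Step 5. The electrophilic bromine may attack the trisubstituted olefins of the side chain, or bromination may occur twice (C2 and C6). The fallback avoids an electrophilic halogen; it sets out from phenol 7 and comes back at triflate 12. i-PrNCO and Et3N in CH2Cl2 would give the N-isopropyl carbamate F3. This is N-silylated in the flask (TMSOTf, TMEDA, Et2O) to the N-silyl carbamate F4, lithiated between the carbamate oxygen and the OMOM group (n-BuLi, TMEDA, −78 °C) and quenched with TMSCl. Mild aqueous NH4Cl work-up removes the N-silyl group and gives the 2-(trimethylsilyl) carbamate F5. Et2NH and DBU in MeCN at 40 °C free the ortho-silylphenol F6, which PhNTf2 converts into 12.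

**Further compounds**

F1 | step 9 | 2-bromo-4-geranyl-3,5-bis(methoxymethoxy)phenyl (E)-3-[3-methoxy-4,5-bis(methoxymethoxy)phenyl]acrylate | COc1cc(/C=C/C(=O)Oc2cc(OCOC)c(C/C=C(\C)CCC=C(C)C)c(OCOC)c2Br)cc(OCOC)c1OCOC
F2 | step 10 | (2R)-6-geranyl-5,7-bis(methoxymethoxy)-2-[3-methoxy-4,5-bis(methoxymethoxy)phenyl]chroman-4-one | COc1cc([C@H]2CC(=O)c3c(cc(OCOC)c(C/C=C(\C)CCC=C(C)C)c3OCOC)O2)cc(OCOC)c1OCOC
F3 | step 5 | 4-geranyl-3,5-bis(methoxymethoxy)phenyl N-isopropylcarbamate | CC(C)NC(=O)Oc1cc(OCOC)c(C/C=C(\C)CCC=C(C)C)c(OCOC)c1
F4 | step 5 | 4-geranyl-3,5-bis(methoxymethoxy)phenyl N-isopropyl-N-(trimethylsilyl)carbamate | CC(C)N(C(=O)Oc1cc(OCOC)c(C/C=C(\C)CCC=C(C)C)c(OCOC)c1)[Si](C)(C)C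
F5 | step 5 | 4-geranyl-3,5-bis(methoxymethoxy)-2-(trimethylsilyl)phenyl N-isopropylcarbamate | CC(C)NC(=O)Oc1cc(OCOC)c(C/C=C(\C)CCC=C(C)C)c(OCOC)c1[Si](C)(C)C
F6 | step 5 | 4-geranyl-3,5-bis(methoxymethoxy)-2-(trimethylsilyl)phenol | Oc1cc(OCOC)c(C/C=C(\C)CCC=C(C)C)c(OCOC)c1[Si](C)(C)C
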